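The product is what I watched. In this flask it forms as starting material meets reagent crossing from the second phase, so I followed one molecule of starting material and asked for its odds of having reacted: product over starting material left.

| flask | starting material | reagent in the second phase | remark | time | volume of the second phase over the first |
|---|---|---|---|---|---|
| south-east | 0.050 M | 1.05 equiv | run made earlier |  |  |
| south | 0.075 M | 1.05 equiv | run made earlier |  |  |
| north-east | 0.10 M | 1.6 equiv | run made earlier |  |  |
| flask | 0.10 M | 1.05 equiv |  | 1.0 h | 1.0 |

- south-east (time / min: product / %): 3.00: 3.4; 6.00: 7.1; 15.0: 16.8; 40.0: 35.1
- south (time / min: product / %): 3.00: 4.5; 6.00: 9.5; 15.0: 22.2; 40.0: 44.3
- north-east (time / min: product / %): 10.0: 29.4; 20.0: 47.5; 25.0: 53.8; 40.0: 66.2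

(standard deviation of a reading: 0.3 percentage points)

- in the second phase: reagent in the second phase; everything else is in the first
- charges count per volume of the first phase; a concentration in a rate is the amount of a species over the volume of its own phase; every rate counts per litre of the first phase
- the earlier runs hold the two phases in the same ratio of volumes as the flask asked about

- alder: doubling the amount of reagent in the second phase, all else as stated
- cedar: doubling the transfer coefficient of the reagent in the second phase, all else as stated

- amount of product at 1.0 h, in percent of the starting material charged
- the change that raises the amount of product at 1.0 h, in percent of the starting material charged most ("none" if none brings more than 2 percentage points) (alder / cedar / none)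
- amount of product at 1.0 h, in percent of the starting material charged, after cedar

I took the first instants from the south-east run. Its second interval gave 3.7 percentage points against 3.4% in the first, a gain of 0.3 points, the size of one reading's scatter and less than the margin. The start-up was therefore short, and I gave cedar, which quickens the crossing, no more than that gain.

In the middle, 1.05 equiv made the charges of the partners nearly equal, so by charge starting material is the limiting reagent, though barely, and I reckoned as if the two fell together. On that assumption the odds grow in step with time and with the charge. I named the even time, the time at which a flask with 0.10 M and 1.05 equiv holds as much product as starting material, the half-life of a second-order reaction. The last south reading gave 37.7 min, and the south-east run gave 37.0 min.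

For the end, the same assumption makes the fraction of product time over time plus even time, so I reckoned 61.4%, and 61.7% after cedar. Extra reagent showed in the north-east run: 66.2% at 40.0 min, more than the 51.5% the even time gives for 1.05 equiv. I therefore chose alder. The reading to watch is the one near the even time.

The forecast gave 59%, alder and 59.3%, saying “Cedar only shortens the lag”.

The flask gave 60.4%, 60.6% after cedar, and alder added 25 points.

    starting material + reagent in the reaction phase → product (k = 0.480 M⁻¹ min⁻¹)
    reagent in the reaction phase ⇌ reagent in the second phase, rate k2*([reagent in the reaction phase] - [reagent in the second phase]/K2) per volume of the first phase (partition coefficient = 0.720, kL = 0.440 min⁻¹)
    2 reagent in the reaction phase → homo dimer (k = 0.0830 M⁻¹ min⁻¹)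

In this flask, product and starting material stood equal at 0.637 h, against my even time of 37.7 min. For the neighbouring flask with 0.060 M of starting material, the even time stretches to 62.9 min, which gives 48.8% at 1.0 h. That neighbouring flask held 48.9% of product.

The earlier runs and the new flask stem from a simulated flask with made-up constants, noise included.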